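**Retrosynthetic overview**

1. Numbering: C1 = carboxyl carbon, C3–C6 = the four carbons of the 1,2-dioxane (O–O bridges C3 and C6), C8 = side-chain methine, C9–C16 = methylene chain, then phenyl.
2. Enabling feature: C6, the quaternary ring carbon that carries a peroxide oxygen, stands 1,3 to C8 across C7. Kept at the carboxyl level, C6–C7–C8 with the C8 methyl is a crotonate and C8 is its β-carbon. C8–C9 is therefore cut back to the C14 Grignard reagent plus that acceptor (catalytic asymmetric conjugate addition).
3. The crotonate is tethered through its ester oxygen to the chiral-pool C3–C5 unit (C4 stereocentre). An O-to-C acyl shift turns the tether into the C5–C6 bond, and oxidation gives the C3 aldehyde/C6 ketone.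
4. Only ring formed: the 1,2-dioxane, closed by double addition of H2O2 to C3=O and C6=O. C6–CH3 and then C3–C2 are made by two axial substitutions through peroxycarbenium ions, both steered by C4.
5. Ester hydrolysis gives the acid.

Key step: step 2

Assumption: the (S,R)-configured ferrocenyl diphosphine is taken to deliver linear alkyl groups to the Si face of the crotonate β-carbon; should the opposite sense be found, its mirror image is used.

Step 1
Reactants: 1 (E)-but-2-enoic acid; 2 (R)-3-bromo-2-methylpropan-1-ol
Product: 3 (2R)-3-bromo-2-methylpropyl (E)-but-2-enoate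
Conditions: DCC, DMAP (10 mol %), CH2Cl2, 0 °C to rt
Reagents that add atoms: none
Why: Steglich esterification acylates the primary alcohol under neutral conditions that should leave the conjugated E-alkene, the primary bromide and the stereocentre (future C4) untouched.

Step 2
Reactants: 3 (2R)-3-bromo-2-methylpropyl (E)-but-2-enoate; 4 (8-bromooctyl)benzene
Product: 7 (2R)-3-bromo-2-methylpropyl (3R)-3-methyl-11-phenylundecanoate, via Grignard reagent 5 (not isolated), via magnesium enolate 6 (not isolated)
Conditions: 4, Mg, Et2O, reflux; then added to 3, CuBr·SMe2 (1 mol %), (S)-1-[(R)-2-(diphenylphosphino)ferrocenyl]ethyldicyclohexylphosphine (Josiphos, 1.2 mol %), t-BuOMe, −75 °C; 1 M HCl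
Reagents that add atoms: none
Why: The Grignard reagent 5 alkylates the chiral monovalent copper–diphosphine complex, the resulting alkylcopper species binds the s-cis crotonate 3 as a π-complex, adds oxidatively at the β-carbon to a trivalent σ-copper intermediate and forms C8–C9 by reductive elimination, which leaves magnesium enolate 6 for protonation on work-up. The closest known reaction type is exactly this one, the copper/ferrocenyl-diphosphine-catalysed enantioselective conjugate addition of linear alkyl Grignard reagents to crotonic esters. No ring is closed. The one new stereocentre, C8, is controlled by the ligand alone (alkyl delivery to the Si face of the β-carbon gives R), because the C4 centre in the alkoxy part is too remote to interfere. The step needs 1,4- over 1,2-addition and a spectator primary bromide: the unhindered methyl-substituted β-carbon and the fast catalysed pathway at −75 °C secure the first, and at that temperature neither 5 nor the weakly nucleophilic enolate 6 should displace bromide. In one operation two simple pieces become a product that holds 22 of the 25 carbons, the only stereocentre that the ring cannot control, C6 at the oxidation level from which the peroxide carbon is later developed, and the bromide and ester oxygen placed for the acyl shift of step 3.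

Step 3
Reactants: 7 (2R)-3-bromo-2-methylpropyl (3R)-3-methyl-11-phenylundecanoate
Product: 9 (2S,6R)-1-hydroxy-2,6-dimethyl-14-phenyltetradecan-4-one, via samarium hemiketal alkoxide 8 (not isolated)
Conditions: SmI2 (2.5 equiv), NiI2 (2 mol %), THF, 0 °C to rt; 0.1 M HCl
Reagents that add atoms: none
Why: Intramolecular samarium Barbier reaction (nucleophilic acyl substitution): two one-electron transfers from divalent samarium turn the C5–Br bond into an alkylsamarium that attacks the ester carbonyl through a five-membered transition state (5-exo-trig), and the tetrahedral alkoxide 8 masks the new C6 ketone until work-up, so that the ester tether is exchanged for the C5–C6 bond without touching C4 or C8.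

Step 4
Reactants: 9 (2S,6R)-1-hydroxy-2,6-dimethyl-14-phenyltetradecan-4-one
Product: 10 (2S,6R)-2,6-dimethyl-4-oxo-14-phenyltetradecanal
Conditions: Dess–Martin periodinane, CH2Cl2, 0 °C to rt
Reagents that add atoms: none
Why: Dess–Martin oxidation works under neutral, non-enolising conditions, oxidises the open hydroxy ketone that is in equilibrium with its lactol, and should leave the epimerisable C4 centre and the aldol-prone 1,4-keto aldehyde intact.

Step 5
Reactants: 10 (2S,6R)-2,6-dimethyl-4-oxo-14-phenyltetradecanal
Product: 12 (4S)-3,6-dimethoxy-4-methyl-6-[(2R)-2-methyl-10-phenyldecyl]-1,2-dioxane (anomer mixture at C3 and C6), via dioxane-3,6-diol 11 (not isolated)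
Conditions: urea·H2O2 (1.1 equiv), p-TsOH·H2O (10 mol %), MeCN, 0 °C; then MeOH, 4 Å molecular sieves, rt
Reagents that add atoms: hydrogen peroxide (used as its urea adduct), OO; methanol, CO
Why: Acid-catalysed perhydrolysis of a 1,4-dicarbonyl compound is a known route to 1,2-dioxane-3,6-diols: H2O2 adds to the aldehyde, the hydroperoxide closes onto the C6 ketone (6-exo-trig), and acetal exchange with methanol gives the stable bis-peroxyacetal 12, whose two anomeric centres may be mixtures because both are ionised later.

Step 6
Reactants: 12 (4S)-3,6-dimethoxy-4-methyl-6-[(2R)-2-methyl-10-phenyldecyl]-1,2-dioxane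
Product: 14 (4S,6R)-3-methoxy-4,6-dimethyl-6-[(2R)-2-methyl-10-phenyldecyl]-1,2-dioxane (anomer mixture at C3), via peroxycarbenium ion 13 (not isolated)
Conditions: AlMe3 (3 equiv), CH2Cl2, −78 to −20 °C; then H2O
Reagents that add atoms: trimethylaluminium, C[Al](C)C
Why: Proposed new method: AlMe3 binds and ionises the tertiary C6 methoxy group faster than the secondary C3 one, the six-membered peroxycarbenium ion 13 adopts the half-chair with the C4 methyl and the C6 side chain pseudo-equatorial, and methyl is passed from the aluminate along the axial trajectory (chair-like transition state), that is trans to the C4 methyl, which sets C6 as R; the closest known reaction types are the Lewis-acid-mediated substitution of cyclic peroxyketals by allylsilanes and silyl ketene acetals through peroxycarbenium ions and the axial methylation of cyclic ketals and glycosyl-type donors with AlMe3, which tolerates a trioxane peroxide, whereas a methyl-metal nucleophile has not yet been combined with a peroxycarbenium ion.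

Step 7
Reactants: 14 (4S,6R)-3-methoxy-4,6-dimethyl-6-[(2R)-2-methyl-10-phenyldecyl]-1,2-dioxane
Product: 16 methyl 2-[(3S,4S,6R)-4,6-dimethyl-6-[(2R)-2-methyl-10-phenyldecyl]-1,2-dioxan-3-yl]acetate, via peroxycarbenium ion 15 (not isolated)
Conditions: CH2=C(OMe)OTBS (2 equiv), TMSOTf (20 mol %), CH2Cl2, −78 °C
Reagents that add atoms: 1-(tert-butyldimethylsilyloxy)-1-methoxyethene, C=C(OC)O[Si](C)(C)C(C)(C)C
Why: Substitution of a cyclic peroxyacetal by a silyl ketene acetal through a peroxycarbenium ion is a known Mukaiyama-type reaction: ion 15 is locked in the half-chair with the C4 methyl and the C6 side chain pseudo-equatorial, and axial attack, as in the formation of axial C-glycosides next to an equatorial substituent, places the acetate unit cis to the C4 methyl and sets C3 as S.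

Step 8
Reactants: 16 methyl 2-[(3S,4S,6R)-4,6-dimethyl-6-[(2R)-2-methyl-10-phenyldecyl]-1,2-dioxan-3-yl]acetate
Product: 17 2-[(3S,4S,6R)-4,6-dimethyl-6-[(2R)-2-methyl-10-phenyldecyl]-1,2-dioxan-3-yl]acetic acid
Conditions: LiOH, THF/H2O, 0 °C to rt; then 1 M HCl to pH 3
Reagents that add atoms: lithium hydroxide, [Li+].[OH-]
Why: Saponification of the unhindered methyl ester with LiOH at low temperature should be faster than base-induced opening of the β-peroxy ester at C3 and affects no stereocentre.

**Compound list**

1 | (E)-but-2-enoic acid (crotonic acid) | C/C=C/C(=O)O | starting material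
2 | (R)-3-bromo-2-methylpropan-1-ol | BrC[C@H](C)CO | starting material
3 | (2R)-3-bromo-2-methylpropyl (E)-but-2-enoate | C/C=C/C(=O)OC[C@@H](C)CBr | intermediate
4 | (8-bromooctyl)benzene | BrCCCCCCCCc1ccccc1 | starting material
5 | (8-phenyloctyl)magnesium bromide | Br[Mg]CCCCCCCCc1ccccc1 | intermediate
6 | bromomagnesium enolate of ester 7 | C[C@H](CCCCCCCCc1ccccc1)C=C(O[Mg]Br)OC[C@@H](C)CBr | intermediate
7 | (2R)-3-bromo-2-methylpropyl (3R)-3-methyl-11-phenylundecanoate | C[C@H](CCCCCCCCc1ccccc1)CC(=O)OC[C@@H](C)CBr | intermediate
8 | diiodosamarium alkoxide of the cyclic hemiketal (2-oxidotetrahydrofuran) | C[C@H](CCCCCCCCc1ccccc1)CC1(O[Sm](I)I)C[C@H](C)CO1 | intermediate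
9 | (2S,6R)-1-hydroxy-2,6-dimethyl-14-phenyltetradecan-4-one | C[C@H](CCCCCCCCc1ccccc1)CC(=O)C[C@H](C)CO | intermediate
10 | (2S,6R)-2,6-dimethyl-4-oxo-14-phenyltetradecanal | C[C@H](CCCCCCCCc1ccccc1)CC(=O)C[C@H](C)C=O | intermediate
11 | (4S)-4-methyl-6-[(2R)-2-methyl-10-phenyldecyl]-1,2-dioxane-3,6-diol (anomer mixture) | C[C@H](CCCCCCCCc1ccccc1)CC1(O)C[C@H](C)C(O)OO1 | intermediate
12 | (4S)-3,6-dimethoxy-4-methyl-6-[(2R)-2-methyl-10-phenyldecyl]-1,2-dioxane (anomer mixture) | C[C@H](CCCCCCCCc1ccccc1)CC1(OC)C[C@H](C)C(OC)OO1 | intermediate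
13 | cyclic peroxycarbenium ion, cationic at C6, C3 methoxy retained | C[C@H](CCCCCCCCc1ccccc1)CC1=[O+]OC(OC)[C@@H](C)C1 | intermediate
14 | (4S,6R)-3-methoxy-4,6-dimethyl-6-[(2R)-2-methyl-10-phenyldecyl]-1,2-dioxane (anomer mixture at C3) | C[C@H](CCCCCCCCc1ccccc1)C[C@]1(C)C[C@H](C)C(OC)OO1 | intermediate
15 | cyclic peroxycarbenium ion, cationic at C3 | C[C@H](CCCCCCCCc1ccccc1)C[C@]1(C)C[C@H](C)C=[O+]O1 | intermediate
16 | methyl 2-[(3S,4S,6R)-4,6-dimethyl-6-[(2R)-2-methyl-10-phenyldecyl]-1,2-dioxan-3-yl]acetate | C[C@H](CCCCCCCCc1ccccc1)C[C@]1(C)C[C@H](C)[C@H](CC(=O)OC)OO1 | intermediate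
17 | 2-[(3S,4S,6R)-4,6-dimethyl-6-[(2R)-2-methyl-10-phenyldecyl]-1,2-dioxan-3-yl]acetic acid | C[C@H](CCCCCCCCc1ccccc1)C[C@]1(C)C[C@H](C)[C@H](CC(=O)O)OO1 | target

Total step count: 8. Longest linear sequence: 8 steps (from 1 or 2; bromide 4 enters at step 2).

**The three steps most likely to fail**

**Step 6 (Proposed new method).**
- What may go wrong: transfer of methyl to a peroxide oxygen with cleavage of the O–O bond, loss of a proton from ion 13, or parallel ionisation at C3.
- The fallback uses known chemistry and makes the C6–O bond by radical hydroperoxidation instead of making the C6–CH3 bond by substitution. It sets out from 9.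
- Wittig methylenation of the ketone (Ph3P=CH2, THF) gives (2S,6R)-2,6-dimethyl-4-methylidene-14-phenyltetradecan-1-ol F1.
- Mukaiyama–Isayama hydroperoxysilylation (Co(thd)2 with thd = 2,2,6,6-tetramethylheptane-3,5-dionate, O2, Et3SiH, 1,2-dichloroethane) gives (2S,6R)-2,4,6-trimethyl-14-phenyl-4-(triethylsilylperoxy)tetradecan-1-ol F2 in both configurations at the new centre.
- Dess–Martin oxidation gives (2S,6R)-2,4,6-trimethyl-14-phenyl-4-(triethylsilylperoxy)tetradecanal F3.
- HCl in MeOH removes the silyl group, the hydroperoxide closes onto the aldehyde, and the hemiacetal is methylated.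
- This gives 14 beside its C6 epimer (4S,6S)-3-methoxy-4,6-dimethyl-6-[(2R)-2-methyl-10-phenyldecyl]-1,2-dioxane F4, to be separated by chromatography.
- The fallback comes back to the route at 14, at the price of no control at C6.

**Step 5.**
- What may go wrong: capture of the dicarbonyl compound by methanol as an oxygen-bridged five-membered bis-acetal, formation of open-chain geminal hydroperoxides or oligomeric peroxides instead of closure through O–O, and epimerisation at C4.
- The fallback delivers the O–O unit regiospecifically by Criegee ozonolysis. It sets out from 10.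
- Chemoselective Wittig reaction of the aldehyde with Ph3P=CHOMe gives (3S,7R)-1-methoxy-3,7-dimethyl-15-phenylpentadec-1-en-5-one F5.
- Ozone in CH2Cl2/MeOH at −78 °C cleaves the enol ether towards the carbonyl oxide at C3. Methanol traps it, and the methoxy hydroperoxide adds to the C6 ketone to give (5S)-6-methoxy-5-methyl-3-[(2R)-2-methyl-10-phenyldecyl]-1,2-dioxan-3-ol F6.
- MeOH with catalytic p-TsOH then comes back to the route at 12.

**Step 3.**
- What may go wrong: protonation of the alkylsamarium before it attacks (simple loss of bromine), 1,3-elimination with expulsion of the carboxylate, or further reduction of the ketone once it is set free.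
- The fallback replaces the tethered acyl shift by an intermolecular ketone synthesis. It sets out from 7 and from 2.
- Ester 7 is converted with MeNHOMe·HCl and i-PrMgCl into (3R)-N-methoxy-N,3-dimethyl-11-phenylundecanamide F7.
- Alcohol 2 is silylated (TBSCl, imidazole) to [(2R)-3-bromo-2-methylpropoxy](tert-butyl)dimethylsilane F8.
- F8 is turned with Mg into [(2R)-3-(tert-butyldimethylsilyloxy)-2-methylpropyl]magnesium bromide F9.
- Addition of F9 to the Weinreb amide gives (2S,6R)-1-(tert-butyldimethylsilyloxy)-2,6-dimethyl-14-phenyltetradecan-4-one F10.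
- Bu4NF comes back to the route at 9.

Further compounds
F1 | step 6 | (2S,6R)-2,6-dimethyl-4-methylidene-14-phenyltetradecan-1-ol | C[C@H](CCCCCCCCc1ccccc1)CC(=C)C[C@H](C)CO
F2 | step 6 | (2S,6R)-2,4,6-trimethyl-14-phenyl-4-(triethylsilylperoxy)tetradecan-1-ol (both C4 epimers) | C[C@H](CCCCCCCCc1ccccc1)CC(C)(OO[Si](CC)(CC)CC)C[C@H](C)CO
F3 | step 6 | (2S,6R)-2,4,6-trimethyl-14-phenyl-4-(triethylsilylperoxy)tetradecanal (both C4 epimers) | C[C@H](CCCCCCCCc1ccccc1)CC(C)(OO[Si](CC)(CC)CC)C[C@H](C)C=O
F4 | step 6 | (4S,6S)-3-methoxy-4,6-dimethyl-6-[(2R)-2-methyl-10-phenyldecyl]-1,2-dioxane | C[C@H](CCCCCCCCc1ccccc1)C[C@@]1(C)C[C@H](C)C(OC)OO1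
F5 | step 5 | (3S,7R)-1-methoxy-3,7-dimethyl-15-phenylpentadec-1-en-5-one (E/Z mixture) | C[C@H](CCCCCCCCc1ccccc1)CC(=O)C[C@H](C)C=COC
F6 | step 5 | (5S)-6-methoxy-5-methyl-3-[(2R)-2-methyl-10-phenyldecyl]-1,2-dioxan-3-ol (anomer mixture) | C[C@H](CCCCCCCCc1ccccc1)CC1(O)C[C@H](C)C(OC)OO1
F7 | step 3 | (3R)-N-methoxy-N,3-dimethyl-11-phenylundecanamide | C[C@H](CCCCCCCCc1ccccc1)CC(=O)N(C)OC
F8 | step 3 | [(2R)-3-bromo-2-methylpropoxy](tert-butyl)dimethylsilane | BrC[C@H](C)CO[Si](C)(C)C(C)(C)C
F9 | step 3 | [(2R)-3-(tert-butyldimethylsilyloxy)-2-methylpropyl]magnesium bromide | Br[Mg]C[C@H](C)CO[Si](C)(C)C(C)(C)C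
F10 | step 3 | (2S,6R)-1-(tert-butyldimethylsilyloxy)-2,6-dimethyl-14-phenyltetradecan-4-one | C[C@H](CCCCCCCCc1ccccc1)CC(=O)C[C@H](C)CO[Si](C)(C)C(C)(C)C
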